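**Retrosynthetic overview**

- Feature: ring C5 carries the benzylic carbon C1', which is bonded to the E-trisubstituted alkene C2'=C3' with a methyl group on C3'. This C5–C1'H2–C2'H=C3'(CH3)–C4' unit is cut at C1'–C2' and at C3'–CH3 into a benzylic chloride, a terminal alkyne (C2'≡C3') and AlMe3.
- Arene half: 2,4,5-trihydroxybenzaldehyde → tris-MOM ether → benzylic silyl ether → lithiation and formylation between two OMOM groups (ring C1) → dioxolane → benzylic chloride.
- Enyne half: geranyl acetate supplies C5'–C12' with the E C6'=C7' alkene. Terminal allylic oxidation to the enoic acid, asymmetric hydrogenation (C11', S), reduction, allylic chloride, TIPS ether, then three-carbon propargylation (C2'–C4').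
- End game: desilylation, oxidation of C12' to the acid, then acid hydrolysis of the three MOM ethers and the dioxolane.
- Rings: the benzene ring is bought and no ring of the target is made. The only ring formed is the temporary 1,3-dioxolane on the formyl carbon (step 5), opened again in the last step.

Key step: step 17

Remark: locants are ring C1 (formyl carbon) to C6 with the chain on C5, and chain C1' (benzylic) to C12' (carboxyl); the (S)-ligand in step 11 is chosen on the assumption that the substrate follows the sense of induction known for (E)-2-methylalk-2-enoic acids.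

**Route**

Step 1
Reactants: 1 2,4,5-trihydroxybenzaldehyde
Product: 2 2,4,5-tris(methoxymethoxy)benzaldehyde
Conditions: MOMCl (4.5 equiv), i-Pr2NEt (6 equiv), CH2Cl2, 0 °C → reflux, argon
Reagents that add atoms: chloromethyl methyl ether (MOMCl), COCCl
Why: O-Alkylation of the three phenols by the reactive chloromethyl ether under amine base (Williamson-type etherification) caps every acidic OH as a MOM acetal that later directs lithiation and is removed by acid in the last step.

Step 2
Reactants: 2 2,4,5-tris(methoxymethoxy)benzaldehyde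
Product: 3 [2,4,5-tris(methoxymethoxy)phenyl]methanol
Conditions: NaBH4, MeOH/THF, 0 °C
Reagents that add atoms: none
Why: Borohydride reduction of the aryl aldehyde gives the benzylic alcohol whose carbon becomes C1', and MOM ethers are inert to hydride.

Step 3
Reactants: 3 [2,4,5-tris(methoxymethoxy)phenyl]methanol
Product: 4 tert-butyl(dimethyl){[2,4,5-tris(methoxymethoxy)phenyl]methoxy}silane
Conditions: TBSCl, imidazole, DMF, rt
Reagents that add atoms: tert-butyldimethylsilyl chloride (TBSCl), CC(C)(C)[Si](C)(C)Cl
Why: Imidazole-promoted silylation of the primary alcohol removes the only acidic proton so that the base in step 4 is spent on the ring alone.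

Step 4
Reactants: 4 tert-butyl(dimethyl){[2,4,5-tris(methoxymethoxy)phenyl]methoxy}silane
Product: 6 3-({[tert-butyl(dimethyl)silyl]oxy}methyl)-2,5,6-tris(methoxymethoxy)benzaldehyde, via aryllithium 5 (not isolated)
Conditions: n-BuLi (1.3 equiv), THF, −78 → 0 °C; DMF, −78 °C → rt; aq NH4Cl
Reagents that add atoms: N,N-dimethylformamide (DMF), CN(C)C=O
Why: Directed ortho-metalation takes the ring proton flanked by two OMOM groups, the most acidic and doubly coordinated site (the other ring CH has one OMOM neighbour and a bulky silyloxymethyl neighbour), and formylation of the aryllithium with DMF puts the aldehyde on ring C1.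

Step 5
Reactants: 6 3-({[tert-butyl(dimethyl)silyl]oxy}methyl)-2,5,6-tris(methoxymethoxy)benzaldehyde
Product: 7 tert-butyl{[3-(1,3-dioxolan-2-yl)-2,4,5-tris(methoxymethoxy)phenyl]methoxy}dimethylsilane
Conditions: TMSOCH2CH2OTMS (3 equiv), TMSOTf (5 mol%), CH2Cl2, −78 → −30 °C; pyridine quench
Reagents that add atoms: 1,2-bis(trimethylsilyloxy)ethane, C[Si](C)(C)OCCO[Si](C)(C)C
Why: Noyori acetalisation with the bis-silyl ether of ethylene glycol under catalytic silyl triflate is aprotic and is driven by formation of hexamethyldisiloxane, so the hindered aldehyde should be masked as the dioxolane without the protic acid that would cleave the MOM ethers.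

Step 6
Reactants: 7 tert-butyl{[3-(1,3-dioxolan-2-yl)-2,4,5-tris(methoxymethoxy)phenyl]methoxy}dimethylsilane
Product: 8 [3-(1,3-dioxolan-2-yl)-2,4,5-tris(methoxymethoxy)phenyl]methanol
Conditions: TBAF, THF, 0 °C → rt
Reagents that add atoms: none
Why: Fluoride-induced desilylation cleaves only the Si–O bond and leaves the base-stable MOM ethers and the dioxolane in place.

Step 7
Reactants: 8 [3-(1,3-dioxolan-2-yl)-2,4,5-tris(methoxymethoxy)phenyl]methanol
Product: 10 2-[3-(chloromethyl)-2,5,6-tris(methoxymethoxy)phenyl]-1,3-dioxolane, via mesylate 9 (not isolated)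
Conditions: MsCl, s-collidine, LiCl, DMF, 0 °C; used at once
Reagents that add atoms: lithium chloride, [Li+].[Cl-]
Why: Sulfonylation followed by SN2 displacement of the benzylic mesylate by chloride in the same flask (Collington–Meyers chlorination) works under buffered, non-acidic conditions that spare all four acetal groups.

Step 8
Reactants: 11 geranyl acetate
Product: 12 (2E,6E)-8-hydroxy-3,7-dimethylocta-2,6-dien-1-yl acetate
Conditions: SeO2 (0.3 equiv), t-BuOOH (3 equiv), salicylic acid (0.1 equiv), CH2Cl2, rt
Reagents that add atoms: tert-butyl hydroperoxide, CC(C)(C)OO; selenium dioxide (SeO2, oxygen carrier), O=[Se]=O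
Why: Catalytic SeO2 allylic oxidation (ene reaction then [2,3]-sigmatropic shift, reoxidised by the hydroperoxide) hydroxylates the E-methyl group of the electron-rich terminal alkene, while the alkene beside the acetoxy group is inductively deactivated, which gives the (E)-allylic alcohol.

Step 9
Reactants: 12 (2E,6E)-8-hydroxy-3,7-dimethylocta-2,6-dien-1-yl acetate
Product: 13 (2E,6E)-3,7-dimethyl-8-oxoocta-2,6-dien-1-yl acetate
Conditions: MnO2 (activated, excess), CH2Cl2, rt
Reagents that add atoms: none
Why: Activated MnO2 oxidises allylic alcohols selectively to enals without isomerising the E alkenes or touching the acetate, and enal already formed in step 8 is pooled here.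

Step 10
Reactants: 13 (2E,6E)-3,7-dimethyl-8-oxoocta-2,6-dien-1-yl acetate
Product: 14 (2E,6E)-8-(acetyloxy)-2,6-dimethylocta-2,6-dienoic acid
Conditions: NaClO2, NaH2PO4, 2-methyl-2-butene, t-BuOH/H2O, 0 °C → rt
Reagents that add atoms: sodium chlorite, [Na+].[O-]Cl=O
Why: Pinnick oxidation (buffered chlorite with an alkene scavenger for HOCl) takes the enal to the (E)-2-methylalk-2-enoic acid with retention of geometry and without chlorinating the second alkene.

Step 11
Reactants: 14 (2E,6E)-8-(acetyloxy)-2,6-dimethylocta-2,6-dienoic acid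
Product: 15 (2S,6E)-8-(acetyloxy)-2,6-dimethyloct-6-enoic acid
Conditions: H2 (about 2 atm), Ru(OAc)2[(S)-H8-BINAP] (0.5 mol%), MeOH, 20 °C
Reagents that add atoms: none
Why: Carboxylate-directed asymmetric hydrogenation (Noyori type) by the divalent ruthenium diacetate complex of (S)-H8-BINAP reduces only the conjugated C=C bond, the chiral ligand controlling the face to which hydrogen is delivered so that C11' is set as S, while the isolated alkene has no coordinating group and stays.

Step 12
Reactants: 15 (2S,6E)-8-(acetyloxy)-2,6-dimethyloct-6-enoic acid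
Product: 16 (2S,6E)-2,6-dimethyloct-6-ene-1,8-diol
Conditions: LiAlH4, THF, 0 °C → rt; aqueous NaOH work-up
Reagents that add atoms: none
Why: LiAlH4 reduction converts the carboxylic acid into the primary alcohol and cleaves the acetate in the same operation, and the stereocentre, next to a carboxylate and then an alkoxide, is not enolised.

Step 13
Reactants: 16 (2S,6E)-2,6-dimethyloct-6-ene-1,8-diol
Product: 17 (2S,6E)-8-chloro-2,6-dimethyloct-6-en-1-ol
Conditions: NCS, Me2S (slight excess of each), CH2Cl2, −30 → 0 °C
Reagents that add atoms: N-chlorosuccinimide, O=C1CCC(=O)N1Cl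
Why: Corey–Kim chlorination (NCS and Me2S give a chlorosulfonium salt that turns the alcohol into an alkoxysulfonium leaving group) is selective for allylic over saturated alcohols, whose alkoxysulfonium salt is not displaced at low temperature and reverts to the alcohol on work-up, so only C5' is chlorinated without allylic transposition.

Step 14
Reactants: 17 (2S,6E)-8-chloro-2,6-dimethyloct-6-en-1-ol
Product: 18 {[(2S,6E)-8-chloro-2,6-dimethyloct-6-en-1-yl]oxy}tri(propan-2-yl)silane
Conditions: TIPSOTf, 2,6-lutidine, CH2Cl2, −78 → 0 °C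
Reagents that add atoms: triisopropylsilyl trifluoromethanesulfonate (TIPSOTf), CC(C)[Si](OS(=O)(=O)C(F)(F)F)(C(C)C)C(C)C
Why: Silylation of the remaining primary alcohol with the silyl triflate and a hindered pyridine base is fast at low temperature, leaves the allylic chloride untouched and gives an ether that survives organolithium and organoaluminium reagents.

Step 15
Reactants: 18 {[(2S,6E)-8-chloro-2,6-dimethyloct-6-en-1-yl]oxy}tri(propan-2-yl)silane; 19 1-(trimethylsilyl)propyne
Product: 21 {[(2S,6E)-2,6-dimethyl-11-(trimethylsilyl)undec-6-en-10-yn-1-yl]oxy}tri(propan-2-yl)silane, via lithiated propyne 20 (not isolated)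
Conditions: 19 (1.5 equiv), n-BuLi (1.4 equiv), THF, −78 → −20 °C; then 18, −78 → 0 °C
Reagents that add atoms: none
Why: SN2 alkylation of 3-lithio-1-(trimethylsilyl)propyne at the unhindered CH2 terminus of the primary allylic chloride forms C4'–C5', the silyl group keeping the nucleophile propargylic instead of allenic, and the E alkene is not transposed.

Step 16
Reactants: 21 {[(2S,6E)-2,6-dimethyl-11-(trimethylsilyl)undec-6-en-10-yn-1-yl]oxy}tri(propan-2-yl)silane
Product: 22 {[(2S,6E)-2,6-dimethylundec-6-en-10-yn-1-yl]oxy}tri(propan-2-yl)silane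
Conditions: K2CO3, MeOH, rt
Reagents that add atoms: none
Why: Base-mediated methanolysis of the alkynyl C–Si bond (protodesilylation) frees the terminal alkyne, whereas the hindered triisopropylsilyl ether is stable to K2CO3 in methanol.

Step 17
Reactants: 22 {[(2S,6E)-2,6-dimethylundec-6-en-10-yn-1-yl]oxy}tri(propan-2-yl)silane; 10 2-[3-(chloromethyl)-2,5,6-tris(methoxymethoxy)phenyl]-1,3-dioxolane
Product: 24 2-{2,5,6-tris(methoxymethoxy)-3-[(2E,6E,11S)-3,7,11-trimethyl-12-{[tri(propan-2-yl)silyl]oxy}dodeca-2,6-dien-1-yl]phenyl}-1,3-dioxolane, via alkenylalane 23 (not isolated)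
Conditions: 22, AlMe3 (2 equiv), Cp2ZrCl2 (0.25 equiv), ClCH2CH2Cl, 0 °C → rt; volatiles removed in vacuo, THF; then 10, NiCl2(PPh3)2 (5 mol%)/n-BuLi (10 mol%), THF, 0 °C → rt
Reagents that add atoms: trimethylaluminium (AlMe3), C[Al](C)C
Why: A methylzirconocene species formed from Cp2ZrCl2 and AlMe3 adds syn across the terminal alkyne with methyl on the internal carbon C3', and exchange with aluminium leaves the dimethylalanyl group on C2' cis to the new methyl (Negishi zirconium-catalysed carboalumination). After removal of excess AlMe3 and change to THF, zerovalent nickel made from NiCl2(PPh3)2 and n-BuLi inserts into the benzylic C–Cl bond of 10, the alkenyl group moves from aluminium to nickel and reductive elimination forms C1'–C2' with retention of the alkene geometry, the closest known reaction type being nickel-catalysed cross-coupling of carboalumination-derived alkenylalanes with electron-rich benzylic chlorides. No ring is closed and no stereocentre is formed, and C11' is a remote spectator. The selectivity required is the E geometry of C2'=C3', which follows from regioselective syn methylalumination of a terminal alkyne (metal to the CH terminus) and stereoretentive coupling, so that C1' ends cis to the C3' methyl. The 1,5-enyne is a standard carboalumination substrate, the C6'=C7' alkene and the TIPS ether do not react, and in THF the aluminium centre is coordinated by solvent, which should keep it from opening the MOM ethers or the dioxolane.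

Step 18
Reactants: 24 2-{2,5,6-tris(methoxymethoxy)-3-[(2E,6E,11S)-3,7,11-trimethyl-12-{[tri(propan-2-yl)silyl]oxy}dodeca-2,6-dien-1-yl]phenyl}-1,3-dioxolane
Product: 25 (2S,6E,10E)-12-[3-(1,3-dioxolan-2-yl)-2,4,5-tris(methoxymethoxy)phenyl]-2,6,10-trimethyldodeca-6,10-dien-1-ol
Conditions: TBAF, THF, rt
Reagents that add atoms: none
Why: Fluoride-mediated desilylation removes the TIPS group from the primary alcohol under basic conditions that leave the MOM ethers, the dioxolane and both alkenes unchanged.

Step 19
Reactants: 25 (2S,6E,10E)-12-[3-(1,3-dioxolan-2-yl)-2,4,5-tris(methoxymethoxy)phenyl]-2,6,10-trimethyldodeca-6,10-dien-1-ol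
Product: 26 (2S,6E,10E)-12-[3-(1,3-dioxolan-2-yl)-2,4,5-tris(methoxymethoxy)phenyl]-2,6,10-trimethyldodeca-6,10-dienal
Conditions: Dess–Martin periodinane, pyridine, CH2Cl2, 0 °C → rt
Reagents that add atoms: none
Why: Dess–Martin oxidation under pyridine buffering gives the α-methyl aldehyde at neutral pH without epimerising C11' or hydrolysing the acetals.

Step 20
Reactants: 26 (2S,6E,10E)-12-[3-(1,3-dioxolan-2-yl)-2,4,5-tris(methoxymethoxy)phenyl]-2,6,10-trimethyldodeca-6,10-dienal
Product: 27 (2S,6E,10E)-12-[3-(1,3-dioxolan-2-yl)-2,4,5-tris(methoxymethoxy)phenyl]-2,6,10-trimethyldodeca-6,10-dienoic acid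
Conditions: NaClO2, NaH2PO4, 2-methyl-2-butene (large excess), t-BuOH/H2O, 0 °C
Reagents that add atoms: sodium chlorite, [Na+].[O-]Cl=O
Why: Pinnick oxidation at buffered pH converts the aldehyde into the carboxylic acid without epimerisation, the excess scavenger protecting the two trisubstituted alkenes and the electron-rich ring from HOCl.

Step 21
Reactants: 27 (2S,6E,10E)-12-[3-(1,3-dioxolan-2-yl)-2,4,5-tris(methoxymethoxy)phenyl]-2,6,10-trimethyldodeca-6,10-dienoic acid
Product: 28 (2S,6E,10E)-12-(3-formyl-2,4,5-trihydroxyphenyl)-2,6,10-trimethyldodeca-6,10-dienoic acid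
Conditions: 3 M aq HCl, THF, 40 °C, degassed, argon
Reagents that add atoms: water, O
Why: Acid-catalysed acetal hydrolysis cleaves the three MOM ethers and the dioxolane in one operation, an alcohol-free medium avoids esterifying the acid, and mild temperature with exclusion of air should limit addition of the C6 phenol to the C2'=C3' alkene and oxidation of the hydroxyquinol.

**Compound list**

1 | 2,4,5-trihydroxybenzaldehyde | O=Cc1cc(O)c(O)cc1O | starting material
2 | 2,4,5-tris(methoxymethoxy)benzaldehyde | O=Cc1cc(OCOC)c(OCOC)cc1OCOC | intermediate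
3 | [2,4,5-tris(methoxymethoxy)phenyl]methanol | OCc1cc(OCOC)c(OCOC)cc1OCOC | intermediate
4 | tert-butyl(dimethyl){[2,4,5-tris(methoxymethoxy)phenyl]methoxy}silane | CC(C)(C)[Si](C)(C)OCc1cc(OCOC)c(OCOC)cc1OCOC | intermediate
5 | [3-({[tert-butyl(dimethyl)silyl]oxy}methyl)-2,5,6-tris(methoxymethoxy)phenyl]lithium (formed in the flask, step 4) | [Li]c1c(OCOC)c(CO[Si](C)(C)C(C)(C)C)cc(OCOC)c1OCOC | intermediate
6 | 3-({[tert-butyl(dimethyl)silyl]oxy}methyl)-2,5,6-tris(methoxymethoxy)benzaldehyde | O=Cc1c(OCOC)c(CO[Si](C)(C)C(C)(C)C)cc(OCOC)c1OCOC | intermediate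
7 | tert-butyl{[3-(1,3-dioxolan-2-yl)-2,4,5-tris(methoxymethoxy)phenyl]methoxy}dimethylsilane | CC(C)(C)[Si](C)(C)OCc1cc(OCOC)c(OCOC)c(C2OCCO2)c1OCOC | intermediate
8 | [3-(1,3-dioxolan-2-yl)-2,4,5-tris(methoxymethoxy)phenyl]methanol | OCc1cc(OCOC)c(OCOC)c(C2OCCO2)c1OCOC | intermediate
9 | [3-(1,3-dioxolan-2-yl)-2,4,5-tris(methoxymethoxy)phenyl]methyl methanesulfonate (formed in the flask, step 7) | CS(=O)(=O)OCc1cc(OCOC)c(OCOC)c(C2OCCO2)c1OCOC | intermediate
10 | 2-[3-(chloromethyl)-2,5,6-tris(methoxymethoxy)phenyl]-1,3-dioxolane | ClCc1cc(OCOC)c(OCOC)c(C2OCCO2)c1OCOC | intermediate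
11 | geranyl acetate, (2E)-3,7-dimethylocta-2,6-dien-1-yl acetate | CC(C)=CCC/C(C)=C/COC(C)=O | starting material
12 | (2E,6E)-8-hydroxy-3,7-dimethylocta-2,6-dien-1-yl acetate | CC(=O)OC/C=C(\C)CC/C=C(\C)CO | intermediate
13 | (2E,6E)-3,7-dimethyl-8-oxoocta-2,6-dien-1-yl acetate | CC(=O)OC/C=C(\C)CC/C=C(\C)C=O | intermediate
14 | (2E,6E)-8-(acetyloxy)-2,6-dimethylocta-2,6-dienoic acid | CC(=O)OC/C=C(\C)CC/C=C(\C)C(=O)O | intermediate
15 | (2S,6E)-8-(acetyloxy)-2,6-dimethyloct-6-enoic acid | CC(=O)OC/C=C(\C)CCC[C@H](C)C(=O)O | intermediate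
16 | (2S,6E)-2,6-dimethyloct-6-ene-1,8-diol | OC/C=C(\C)CCC[C@H](C)CO | intermediate
17 | (2S,6E)-8-chloro-2,6-dimethyloct-6-en-1-ol | ClC/C=C(\C)CCC[C@H](C)CO | intermediate
18 | {[(2S,6E)-8-chloro-2,6-dimethyloct-6-en-1-yl]oxy}tri(propan-2-yl)silane | ClC/C=C(\C)CCC[C@H](C)CO[Si](C(C)C)(C(C)C)C(C)C | intermediate
19 | 1-(trimethylsilyl)propyne | CC#C[Si](C)(C)C | starting material
20 | 3-lithio-1-(trimethylsilyl)propyne (formed in the flask, step 15) | [Li]CC#C[Si](C)(C)C | intermediate
21 | {[(2S,6E)-2,6-dimethyl-11-(trimethylsilyl)undec-6-en-10-yn-1-yl]oxy}tri(propan-2-yl)silane | C[Si](C)(C)C#CCC/C=C(\C)CCC[C@H](C)CO[Si](C(C)C)(C(C)C)C(C)C | intermediate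
22 | {[(2S,6E)-2,6-dimethylundec-6-en-10-yn-1-yl]oxy}tri(propan-2-yl)silane | C#CCC/C=C(\C)CCC[C@H](C)CO[Si](C(C)C)(C(C)C)C(C)C | intermediate
23 | dimethyl[(1E,5E,10S)-2,6,10-trimethyl-11-{[tri(propan-2-yl)silyl]oxy}undeca-1,5-dien-1-yl]alane (formed in the flask, step 17) | C[Al](C)/C=C(\C)CC/C=C(\C)CCC[C@H](C)CO[Si](C(C)C)(C(C)C)C(C)C | intermediate
24 | 2-{2,5,6-tris(methoxymethoxy)-3-[(2E,6E,11S)-3,7,11-trimethyl-12-{[tri(propan-2-yl)silyl]oxy}dodeca-2,6-dien-1-yl]phenyl}-1,3-dioxolane | C/C(=C\Cc1cc(OCOC)c(OCOC)c(C2OCCO2)c1OCOC)CC/C=C(\C)CCC[C@H](C)CO[Si](C(C)C)(C(C)C)C(C)C | intermediate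
25 | (2S,6E,10E)-12-[3-(1,3-dioxolan-2-yl)-2,4,5-tris(methoxymethoxy)phenyl]-2,6,10-trimethyldodeca-6,10-dien-1-ol | C/C(=C\Cc1cc(OCOC)c(OCOC)c(C2OCCO2)c1OCOC)CC/C=C(\C)CCC[C@H](C)CO | intermediate
26 | (2S,6E,10E)-12-[3-(1,3-dioxolan-2-yl)-2,4,5-tris(methoxymethoxy)phenyl]-2,6,10-trimethyldodeca-6,10-dienal | C/C(=C\Cc1cc(OCOC)c(OCOC)c(C2OCCO2)c1OCOC)CC/C=C(\C)CCC[C@H](C)C=O | intermediate
27 | (2S,6E,10E)-12-[3-(1,3-dioxolan-2-yl)-2,4,5-tris(methoxymethoxy)phenyl]-2,6,10-trimethyldodeca-6,10-dienoic acid | C/C(=C\Cc1cc(OCOC)c(OCOC)c(C2OCCO2)c1OCOC)CC/C=C(\C)CCC[C@H](C)C(=O)O | intermediate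
28 | (2S,6E,10E)-12-(3-formyl-2,4,5-trihydroxyphenyl)-2,6,10-trimethyldodeca-6,10-dienoic acid (CNP0180353.1) | C/C(=C\Cc1cc(O)c(O)c(C=O)c1O)CC/C=C(\C)CCC[C@H](C)C(=O)O | target

**Step count and risks**

Total steps: 21. Longest linear sequence: 14 steps (steps 8–21, from geranyl acetate 11); the arene branch (steps 1–7) joins at step 17.

Steps most likely to fail:

1. Step 17. Aluminium species may open the dioxolane or the MOM acetals by Lewis-acid ionisation, the benzylic chloride may homocouple or be reduced at nickel, or alkenyl transfer from aluminium may stall. Fallback, setting out from 22 and 10 and returning at 24: the same two bonds are made in two stages with a milder organometallic. The carboalumination of 22 is run as in step 17 and alkenylalane 23 is quenched with I2 to give {[(2S,6E,10E)-11-iodo-2,6,10-trimethylundeca-6,10-dien-1-yl]oxy}tri(propan-2-yl)silane F1. Chloride 10 is converted with Zn dust and LiCl in THF into chloro{[3-(1,3-dioxolan-2-yl)-2,4,5-tris(methoxymethoxy)phenyl]methyl}zinc F2. Negishi coupling of the two with Pd(PPh3)4 (zerovalent palladium, THF, rt) proceeds with retention of alkene geometry and gives 24 without any aluminium reagent meeting the acetals.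

2. Step 5. The silyl triflate may strip MOM groups or ionise the electron-rich benzylic silyl ether, or acetalisation of the di-ortho-substituted aldehyde may stay incomplete. Fallback, setting out from 4 and returning at 7: the formyl carbon is introduced already at the acetal level. Aryllithium 5 is generated from 4 as in step 4 and trapped with diethyl phenyl orthoformate (THF, −78 °C → rt) to give tert-butyl{[3-(diethoxymethyl)-2,4,5-tris(methoxymethoxy)phenyl]methoxy}dimethylsilane F3. Acetal exchange with ethylene glycol and catalytic PPTS in CH2Cl2 at rt, which is far easier than acetalising the hindered aldehyde and mild enough for aryl MOM ethers, then gives 7.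

3. Step 21. Protonation of the C2'=C3' alkene may lead to ring closure by the C6 phenol (chroman formation) or to cation–olefin cyclisation, and the free hydroxyquinol may oxidise during prolonged acid treatment. Fallback, setting out from 27 and returning at 28: the unmasking is split so that no free phenol meets a Brønsted acid. PPTS in wet acetone at rt hydrolyses only the dioxolane and gives (2S,6E,10E)-12-[3-formyl-2,4,5-tris(methoxymethoxy)phenyl]-2,6,10-trimethyldodeca-6,10-dienoic acid F4. TMSOTf with 2,2'-bipyridyl in CH2Cl2/MeCN at 0 °C then exchanges the aryl MOM ethers for aryl trimethylsilyl ethers under basic buffering, the acid being silylated as well, to give trimethylsilyl (2S,6E,10E)-12-{3-formyl-2,4,5-tris[(trimethylsilyl)oxy]phenyl}-2,6,10-trimethyldodeca-6,10-dienoate F5. Brief treatment with water under argon hydrolyses the silyl ethers and the silyl ester to 28.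

**Further compounds**

F1 | step 17 | {[(2S,6E,10E)-11-iodo-2,6,10-trimethylundeca-6,10-dien-1-yl]oxy}tri(propan-2-yl)silane | I/C=C(\C)CC/C=C(\C)CCC[C@H](C)CO[Si](C(C)C)(C(C)C)C(C)C
F2 | step 17 | chloro{[3-(1,3-dioxolan-2-yl)-2,4,5-tris(methoxymethoxy)phenyl]methyl}zinc | Cl[Zn]Cc1cc(OCOC)c(OCOC)c(C2OCCO2)c1OCOC
F3 | step 5 | tert-butyl{[3-(diethoxymethyl)-2,4,5-tris(methoxymethoxy)phenyl]methoxy}dimethylsilane | CCOC(OCC)c1c(OCOC)c(CO[Si](C)(C)C(C)(C)C)cc(OCOC)c1OCOC
F4 | step 21 | (2S,6E,10E)-12-[3-formyl-2,4,5-tris(methoxymethoxy)phenyl]-2,6,10-trimethyldodeca-6,10-dienoic acid | C/C(=C\Cc1cc(OCOC)c(OCOC)c(C=O)c1OCOC)CC/C=C(\C)CCC[C@H](C)C(=O)O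
F5 | step 21 | trimethylsilyl (2S,6E,10E)-12-{3-formyl-2,4,5-tris[(trimethylsilyl)oxy]phenyl}-2,6,10-trimethyldodeca-6,10-dienoate | C/C(=C\Cc1cc(O[Si](C)(C)C)c(O[Si](C)(C)C)c(C=O)c1O[Si](C)(C)C)CC/C=C(\C)CCC[C@H](C)C(=O)O[Si](C)(C)C
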